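**Strategy**

Everything rests on reading C8 as a former ester carbonyl. In the target C8 carries three things, the ether oxygen of ring B, benzylic C7 and the C9 methyl; taking C9 away as a methylene unit leaves the ring B phenyl ester of an O-silylated (R)-3,4,5-trimethoxymandelic acid (ring A). One carbonyl methylenation of that ester with a titanium methylidene creates the C8=C9 bond and delivers the complete C7–C8(–O–aryl)–C9 skeleton as an aryl enol ether, with the hindered aryl ether bond already made by plain acylation and C7 untouched. The C7 hydroxyl then steers hydrogen onto C8=C9 to set C8; a ring B bromide carries the side-chain position.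

Key step: step 6

Remark on numbering: C7 is the benzylic carbon on ring A (3,4,5-trimethoxyphenyl), C8 the carbon bearing the ring B aryloxy oxygen, C9 the methyl. The target is (7R,8R), the threo series.

Assumption: the (S,S)-TsDPEN ruthenium catalyst is taken to give the (R)-α-hydroxy ester, as the aryl–arene contact model predicts for an aryl ketone whose other substituent outranks the aryl group. The configuration and enantiomeric purity are to be confirmed at compound 5, and the (R,R)-ligand is used instead if the sense proves opposite.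

**Route**

Step 1
Reactants: 1 5-bromo-1,2,3-trimethoxybenzene; 2 diethyl oxalate
Product: 4 ethyl 2-oxo-2-(3,4,5-trimethoxyphenyl)acetate, via (3,4,5-trimethoxyphenyl)magnesium bromide 3 (not isolated)
Conditions: Mg, I2 (cat.), THF, reflux; then added to 2 (2 equiv), THF, −78 °C; 1 M HCl quench
Reagents that add atoms: none
Why: Magnesium insertion gives the aryl Grignard reagent, and its inverse addition to excess diethyl oxalate at −78 °C stops at the magnesium hemiketal, which releases the α-keto ester only on acidic work-up (Grignard acylation of an oxalate diester).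

Step 2
Reactants: 4 ethyl 2-oxo-2-(3,4,5-trimethoxyphenyl)acetate
Product: 5 ethyl (R)-2-hydroxy-2-(3,4,5-trimethoxyphenyl)acetate
Conditions: RuCl(p-cymene)[(S,S)-TsDPEN] (1 mol %), HCO2H/Et3N (5:2), DMF, 25 °C
Reagents that add atoms: none
Why: Noyori asymmetric transfer hydrogenation of an aryl α-keto ester, in which the ring A aryl group lies against the cymene ligand and the (S,S)-ligand directs hydride to the face that should give the (R)-alcohol, so C7 is set here by the catalyst; the ester is not reduced.

Step 3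
Reactants: 5 ethyl (R)-2-hydroxy-2-(3,4,5-trimethoxyphenyl)acetate
Product: 6 ethyl (R)-2-[(tert-butyldimethylsilyl)oxy]-2-(3,4,5-trimethoxyphenyl)acetate
Conditions: TBSCl, imidazole, DMF, 25 °C
Reagents that add atoms: tert-butyldimethylsilyl chloride, CC(C)(C)[Si](C)(C)Cl
Why: Imidazole-promoted silylation of a secondary alcohol; imidazole is too weak a base to enolise the mandelate, so C7 keeps its configuration.

Step 4
Reactants: 6 ethyl (R)-2-[(tert-butyldimethylsilyl)oxy]-2-(3,4,5-trimethoxyphenyl)acetate
Product: 7 (R)-2-[(tert-butyldimethylsilyl)oxy]-2-(3,4,5-trimethoxyphenyl)acetic acid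
Conditions: LiOH·H2O, THF/H2O (3:1), 0 °C; then 1 M HCl to pH 3 at 0 °C
Reagents that add atoms: lithium hydroxide, [Li+].[OH-]
Why: Saponification of the ethyl ester by hydroxide at 0 °C is much faster than deprotonation at C7, and the secondary TBS ether resists hydroxide and the brief cold acidification.

Step 5
Reactants: 7 (R)-2-[(tert-butyldimethylsilyl)oxy]-2-(3,4,5-trimethoxyphenyl)acetic acid; 8 4-bromo-2,6-dimethoxyphenol
Product: 9 4-bromo-2,6-dimethoxyphenyl (R)-2-[(tert-butyldimethylsilyl)oxy]-2-(3,4,5-trimethoxyphenyl)acetate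
Conditions: DIC, DMAP (10 mol %), CH2Cl2, 0 °C
Reagents that add atoms: none
Why: Steglich esterification, in which DMAP intercepts the O-acylisourea and the acylpyridinium acylates the phenol oxygen, so the hindered C8–O–aryl bond is made as a simple acylation; low temperature and a catalytic amount of DMAP should keep ketene formation and loss of configuration at C7 negligible.

Step 6
Reactants: 9 4-bromo-2,6-dimethoxyphenyl (R)-2-[(tert-butyldimethylsilyl)oxy]-2-(3,4,5-trimethoxyphenyl)acetate
Product: 10 (R)-5-bromo-2-{[3-(tert-butyldimethylsilyloxy)-3-(3,4,5-trimethoxyphenyl)prop-1-en-2-yl]oxy}-1,3-dimethoxybenzene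
Conditions: Cp2Ti(μ-Cl)(μ-CH2)AlMe2 (0.5 M in toluene, 2 equiv), pyridine (cat.), THF, −40 → 25 °C; 15% aq. NaOH quench at −10 °C; basic Al2O3
Reagents that add atoms: Tebbe reagent Cp2Ti(μ-Cl)(μ-CH2)AlMe2, C[Al-]1(C)C[Ti]([Cl+]1)(C1C=CC=C1)C1C=CC=C1
Why: Tebbe methylenation of an ester: base (pyridine, THF) frees Cp2Ti=CH2 from the titanium–aluminium complex, the methylidene adds across the aryl ester C=O in a [2+2] fashion to an oxatitanacyclobutane, and cycloreversion driven by the Ti=O bond leaves the C8=C9 double bond with both C–O single bonds of the former ester intact. The closest known reaction type is the conversion of simple phenyl esters into 1-aryloxyalkenes with the same reagent. No ring is closed and no stereocentre is formed; the existing C7 centre is only carried through, which is safe because the titanium methylidene is not basic enough to enolise the α-silyloxy ester. The step needs chemoselectivity for the ester carbonyl, and the substrate offers no other carbonyl, while the aryl bromide, the methyl ethers and the TBS ether are inert to the reagent. The aryl ester is more electrophilic than an alkyl ester, which should offset the crowding by the two ortho methoxy groups and the OTBS group, and the cold basic quench with chromatography on basic alumina protects the acid-labile enol ether.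

Step 7
Reactants: 10 (R)-5-bromo-2-{[3-(tert-butyldimethylsilyloxy)-3-(3,4,5-trimethoxyphenyl)prop-1-en-2-yl]oxy}-1,3-dimethoxybenzene
Product: 11 (R)-2-(4-bromo-2,6-dimethoxyphenoxy)-1-(3,4,5-trimethoxyphenyl)prop-2-en-1-ol
Conditions: TBAF (1 M in THF), THF, 0 → 25 °C; aq. NaHCO3 work-up
Reagents that add atoms: none
Why: Fluoride cleavage of the silyl ether under basic, acid-free conditions frees the C7 hydroxyl without touching the acid-sensitive aryl enol ether or the aryl bromide.

Step 8
Reactants: 11 (R)-2-(4-bromo-2,6-dimethoxyphenoxy)-1-(3,4,5-trimethoxyphenyl)prop-2-en-1-ol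
Product: 12 (1R,2R)-2-(4-bromo-2,6-dimethoxyphenoxy)-1-(3,4,5-trimethoxyphenyl)propan-1-ol
Conditions: [Rh(nbd)(dppb)]BF4 (5 mol %), H2 (40 bar), CH2Cl2, 25 °C
Reagents that add atoms: none
Why: Hydroxyl-directed hydrogenation of a 1,1-disubstituted allylic alcohol with a cationic rhodium diphosphine catalyst: the C7 hydroxyl and C8=C9 chelate the metal, the reactive conformer keeps the C7–H bond beside the C8 aryloxy group and turns the ring A aryl group towards the CH2 terminus to avoid allylic 1,2-strain, and hydrogen is delivered to the face syn to the hydroxyl, which should give the 1,2-anti hydroxyl/methyl pattern, that is the threo (7R,8R) ether; the catalyst does not insert into the aryl bromide, and high hydrogen pressure suppresses isomerisation of the allylic alcohol to a ketone.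

Step 9
Reactants: 12 (1R,2R)-2-(4-bromo-2,6-dimethoxyphenoxy)-1-(3,4,5-trimethoxyphenyl)propan-1-ol; 13 (E)-3-(tert-butyldimethylsilyloxy)prop-1-enylboronic acid pinacol ester
Product: 14 (1R,2R)-2-{4-[(E)-3-(tert-butyldimethylsilyloxy)prop-1-en-1-yl]-2,6-dimethoxyphenoxy}-1-(3,4,5-trimethoxyphenyl)propan-1-ol
Conditions: Pd(dppf)Cl2·CH2Cl2 (5 mol %), K2CO3, 1,4-dioxane/H2O (4:1), 80 °C
Reagents that add atoms: none
Why: Suzuki–Miyaura coupling of the aryl bromide with an (E)-alkenyl pinacol boronate proceeds with retention of alkene geometry and tolerates the free secondary alcohol and the silyl ether; the bromide is flanked only by hydrogens and is unhindered.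

Step 10
Reactants: 14 (1R,2R)-2-{4-[(E)-3-(tert-butyldimethylsilyloxy)prop-1-en-1-yl]-2,6-dimethoxyphenoxy}-1-(3,4,5-trimethoxyphenyl)propan-1-ol
Product: 15 (1R,2R)-2-{4-[(E)-3-(tert-butyldimethylsilyloxy)prop-1-en-1-yl]-2,6-dimethoxyphenoxy}-1-(3,4,5-trimethoxyphenyl)propyl acetate
Conditions: Ac2O, pyridine, DMAP (cat.), CH2Cl2, 0 → 25 °C
Reagents that add atoms: acetic anhydride, CC(=O)OC(C)=O
Why: DMAP-catalysed acetylation of the only free hydroxyl group, at C7, with retention because the C7–O bond is not broken.

Step 11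
Reactants: 15 (1R,2R)-2-{4-[(E)-3-(tert-butyldimethylsilyloxy)prop-1-en-1-yl]-2,6-dimethoxyphenoxy}-1-(3,4,5-trimethoxyphenyl)propyl acetate
Product: 16 (1R,2R)-2-{4-[(E)-3-hydroxyprop-1-en-1-yl]-2,6-dimethoxyphenoxy}-1-(3,4,5-trimethoxyphenyl)propyl acetate (CNP0125366.1)
Conditions: TBAF, AcOH (1:1), THF, 0 → 25 °C
Reagents that add atoms: none
Why: Fluoride cleavage of the primary allylic TBS ether, buffered with acetic acid to near neutrality, should leave the C7 acetate unhydrolysed (it cannot migrate, since the two oxygens sit on different rings) and should not ionise the electron-rich cinnamyl alcohol.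

**Compound list**

1 | 5-bromo-1,2,3-trimethoxybenzene | COc1cc(Br)cc(OC)c1OC | starting material
2 | diethyl oxalate | CCOC(=O)C(=O)OCC | starting material
3 | (3,4,5-trimethoxyphenyl)magnesium bromide | COc1cc([Mg]Br)cc(OC)c1OC | intermediate
4 | ethyl 2-oxo-2-(3,4,5-trimethoxyphenyl)acetate | CCOC(=O)C(=O)c1cc(OC)c(OC)c(OC)c1 | intermediate
5 | ethyl (R)-2-hydroxy-2-(3,4,5-trimethoxyphenyl)acetate | COc1cc([C@@H](O)C(=O)OCC)cc(OC)c1OC | intermediate
6 | ethyl (R)-2-[(tert-butyldimethylsilyl)oxy]-2-(3,4,5-trimethoxyphenyl)acetate | COc1cc([C@@H](O[Si](C)(C)C(C)(C)C)C(=O)OCC)cc(OC)c1OC | intermediate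
7 | (R)-2-[(tert-butyldimethylsilyl)oxy]-2-(3,4,5-trimethoxyphenyl)acetic acid | COc1cc([C@@H](O[Si](C)(C)C(C)(C)C)C(=O)O)cc(OC)c1OC | intermediate
8 | 4-bromo-2,6-dimethoxyphenol | COc1cc(Br)cc(OC)c1O | starting material
9 | 4-bromo-2,6-dimethoxyphenyl (R)-2-[(tert-butyldimethylsilyl)oxy]-2-(3,4,5-trimethoxyphenyl)acetate | COc1cc([C@@H](O[Si](C)(C)C(C)(C)C)C(=O)Oc2c(OC)cc(Br)cc2OC)cc(OC)c1OC | intermediate
10 | (R)-5-bromo-2-{[3-(tert-butyldimethylsilyloxy)-3-(3,4,5-trimethoxyphenyl)prop-1-en-2-yl]oxy}-1,3-dimethoxybenzene | COc1cc([C@@H](O[Si](C)(C)C(C)(C)C)C(=C)Oc2c(OC)cc(Br)cc2OC)cc(OC)c1OC | intermediate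
11 | (R)-2-(4-bromo-2,6-dimethoxyphenoxy)-1-(3,4,5-trimethoxyphenyl)prop-2-en-1-ol | COc1cc([C@@H](O)C(=C)Oc2c(OC)cc(Br)cc2OC)cc(OC)c1OC | intermediate
12 | (1R,2R)-2-(4-bromo-2,6-dimethoxyphenoxy)-1-(3,4,5-trimethoxyphenyl)propan-1-ol | COc1cc([C@@H](O)[C@@H](C)Oc2c(OC)cc(Br)cc2OC)cc(OC)c1OC | intermediate
13 | (E)-3-(tert-butyldimethylsilyloxy)prop-1-enylboronic acid pinacol ester | CC(C)(C)[Si](C)(C)OC/C=C/B1OC(C)(C)C(C)(C)O1 | starting material
14 | (1R,2R)-2-{4-[(E)-3-(tert-butyldimethylsilyloxy)prop-1-en-1-yl]-2,6-dimethoxyphenoxy}-1-(3,4,5-trimethoxyphenyl)propan-1-ol | COc1cc([C@@H](O)[C@@H](C)Oc2c(OC)cc(/C=C/CO[Si](C)(C)C(C)(C)C)cc2OC)cc(OC)c1OC | intermediate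
15 | (1R,2R)-2-{4-[(E)-3-(tert-butyldimethylsilyloxy)prop-1-en-1-yl]-2,6-dimethoxyphenoxy}-1-(3,4,5-trimethoxyphenyl)propyl acetate | COc1cc([C@@H](OC(C)=O)[C@@H](C)Oc2c(OC)cc(/C=C/CO[Si](C)(C)C(C)(C)C)cc2OC)cc(OC)c1OC | intermediate
16 | (1R,2R)-2-{4-[(E)-3-hydroxyprop-1-en-1-yl]-2,6-dimethoxyphenoxy}-1-(3,4,5-trimethoxyphenyl)propyl acetate | COc1cc([C@@H](OC(C)=O)[C@@H](C)Oc2c(OC)cc(/C=C/CO)cc2OC)cc(OC)c1OC | target

**Step count and risks**

Total step count: 11. Longest linear sequence: 11 steps (1 to 16); 2, 8 and 13 enter as purchased building blocks.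

Steps most likely to fail:

1. Step 6 (ester methylenation).
What may go wrong: slow or incomplete methylenation of an aryl ester crowded by two ortho methoxy groups and the neighbouring silyloxy group; collapse of the titanacycle with loss of aryloxide instead of titanium oxide; hydrolysis of the enol ether during isolation.
Fallback: it sets out from phenol 8 and Grignard reagent 3 and comes back at 12. The C8–O–aryl bond would be made by Mitsunobu etherification of ethyl (S)-lactate with 8 (PPh3, DIAD, THF, 0 → 25 °C), which inverts the lactate carbon and should give ethyl (R)-2-(4-bromo-2,6-dimethoxyphenoxy)propanoate F1. Reduction with i-Bu2AlH in CH2Cl2 at −78 °C should stop at (R)-2-(4-bromo-2,6-dimethoxyphenoxy)propanal F2, which is used without purification. Addition of 3 to F2 precomplexed with MgBr2·OEt2 in CH2Cl2 at −78 °C should pass through the five-membered magnesium chelate of the aldehyde and aryloxy oxygens (Cram chelate model), with attack on the face away from the C8 methyl, to give the threo alcohol 12.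

2. Step 8 (directed hydrogenation).
What may go wrong: poor facial selectivity if the aryloxy or ortho methoxy oxygens compete with the hydroxyl for rhodium; isomerisation of the allylic alcohol to an α-aryloxy ketone; acid-promoted loss of the enol ether.
Fallback: it sets out from phenol 8 and Grignard reagent 3 and comes back at 12, taking C8 from the chiral pool and setting C7 by catalyst control. Displacement of chloride from (S)-2-chloropropanoic acid by the sodium salt of 8 (NaH, DMF, 50 °C) with inversion should give (R)-2-(4-bromo-2,6-dimethoxyphenoxy)propanoic acid F3. Coupling with MeNH(OMe)·HCl (DIC, N-methylmorpholine, CH2Cl2, 0 °C) gives (R)-2-(4-bromo-2,6-dimethoxyphenoxy)-N-methoxy-N-methylpropanamide F4. Addition of 3 (THF, −20 → 0 °C) gives (R)-2-(4-bromo-2,6-dimethoxyphenoxy)-1-(3,4,5-trimethoxyphenyl)propan-1-one F5. Asymmetric transfer hydrogenation of F5 with RuCl(p-cymene)[(S,S)-TsDPEN] in HCO2H/Et3N should set (7R) by the same model as in step 2. The polar Felkin–Anh preference of the α-aryloxy ketone points the same way, so the threo alcohol 12 is expected.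

3. Step 5 (aryl ester formation).
What may go wrong: slow acylation of the doubly ortho-substituted phenol, rearrangement of the O-acylisourea to the N-acylurea, and base-mediated loss of configuration at C7 through the acylpyridinium or a ketene.
Fallback: it sets out from keto ester 4 and phenol 8 and comes back at 9, forming the aryl ester before the stereocentre exists. LiOH hydrolysis of 4 (THF/H2O, 0 °C) gives 2-oxo-2-(3,4,5-trimethoxyphenyl)acetic acid F6. DIC/DMAP esterification with 8 in CH2Cl2, with no stereocentre to lose, gives 4-bromo-2,6-dimethoxyphenyl 2-oxo-2-(3,4,5-trimethoxyphenyl)acetate F7. Transfer hydrogenation as in step 2 should give 4-bromo-2,6-dimethoxyphenyl (R)-2-hydroxy-2-(3,4,5-trimethoxyphenyl)acetate F8. Silylation with TBSOTf and 2,6-lutidine in CH2Cl2 at −78 °C gives 9.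

Further compounds
F1 | step 6 | ethyl (R)-2-(4-bromo-2,6-dimethoxyphenoxy)propanoate | CCOC(=O)[C@@H](C)Oc1c(OC)cc(Br)cc1OC
F2 | step 6 | (R)-2-(4-bromo-2,6-dimethoxyphenoxy)propanal | O=C[C@@H](C)Oc1c(OC)cc(Br)cc1OC
F3 | step 8 | (R)-2-(4-bromo-2,6-dimethoxyphenoxy)propanoic acid | OC(=O)[C@@H](C)Oc1c(OC)cc(Br)cc1OC
F4 | step 8 | (R)-2-(4-bromo-2,6-dimethoxyphenoxy)-N-methoxy-N-methylpropanamide | CON(C)C(=O)[C@@H](C)Oc1c(OC)cc(Br)cc1OC
F5 | step 8 | (R)-2-(4-bromo-2,6-dimethoxyphenoxy)-1-(3,4,5-trimethoxyphenyl)propan-1-one | COc1cc(C(=O)[C@@H](C)Oc2c(OC)cc(Br)cc2OC)cc(OC)c1OC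
F6 | step 5 | 2-oxo-2-(3,4,5-trimethoxyphenyl)acetic acid | COc1cc(C(=O)C(O)=O)cc(OC)c1OC
F7 | step 5 | 4-bromo-2,6-dimethoxyphenyl 2-oxo-2-(3,4,5-trimethoxyphenyl)acetate | COc1cc(C(=O)C(=O)Oc2c(OC)cc(Br)cc2OC)cc(OC)c1OC
F8 | step 5 | 4-bromo-2,6-dimethoxyphenyl (R)-2-hydroxy-2-(3,4,5-trimethoxyphenyl)acetate | COc1cc([C@@H](O)C(=O)Oc2c(OC)cc(Br)cc2OC)cc(OC)c1OC
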